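Compound numbers refer to the steps and the compound list below. Ring A is numbered from the carboxyl-bearing carbon C1 (C2 OMe, C3 side chain, C6 aryloxy), ring B from the ether carbon C1′ (C2′ OH, C4′ CH3, C6′ CH2OH).

## Analysis of the target

Target 25 is an open, non-fused diaryl ether. Ring A is a benzoic acid (C1) with a methoxy group at C2, the 1,3-dihydroxy-3-methylbutyl chain at C3 and the ether oxygen at C6. Ring B carries the ether oxygen at C1′, a free phenol at C2′, a methyl at C4′ and a hydroxymethyl at C6′. The only stereocentre is the benzylic carbinol carbon on C3, of R configuration; nothing else in the molecule can relay stereochemistry to it, so a chiral reagent must set it. The sensitive points are this benzylic alcohol (ortho to OMe, para to the aryloxy oxygen, hence open to acid ionisation), the tertiary alcohol (dehydration), and the free phenol and benzylic alcohol of ring B. The main difficulty is the ether bond: C1′ has two ortho substituents, and C6 sits next to C1, which is itself wedged between C6–O and C2–OMe, so ring A is 1,2,3,4-tetrasubstituted and substitution or copper coupling would meet hindrance on both sides. A second difficulty is telling five oxygen functions apart while keeping one methyl ether. The feature used here is that the aryloxy carbon C6 and the carboxyl carbon C1 are adjacent and C1 has the C2 methoxy group on its other side. That is exactly the pattern left when a nucleophile and an electrophile add across the C1–C6 triple bond of a 3-methoxy-type aryne, with ring B entering simply as a hindered phenoxide.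

## Retrosynthetic reasoning

**Protecting groups (25 ⇐ 24 ⇐ 23).** The last operations are kept to deprotection. The two side-chain hydroxyls are masked together as one acetonide, the ring B benzylic alcohol as a silyl ether and the C2′ phenol as an allyl ether. A methyl ether on C2′ could not be removed beside the C2 methoxy group, which must stay. None of these groups offers a proton to an aryl anion, and none needs strong acid or hydrogenolysis for removal.

**Aryne three-component coupling (23 ⇐ 12 + 18 + 19).** The C6–O and C1–CO2H bonds are cut together. This leads back to aryne 21 (C1–C6 triple bond), released from ortho-silylaryl triflate 12, to the ring B phenol 18 as its phenoxide 20, and to carbon dioxide 19. The cut is made here because it removes both hindered bonds in one step and turns the hindrance of 18 into a non-issue: the phenoxide attacks an unhindered sp carbon. The forward reaction has to add the phenoxide at C6 (not C1) and trap the C1 anion 22 with 19 before it finds a proton.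

**Aryne precursor (12 ⇐ 11 ⇐ 10 ⇐ 8).** The triflate comes from phenol 11, and the C1 silyl group from directed metalation of carbamate 8, through aryllithium 9, at the position between the carbamate oxygen and the methoxy group. The forward steps must metalate C1 and not C5, and must remove the carbamate without touching the C–Si bond or the acetonide.

**Side chain (8 ⇐ 7 ⇐ 6 ⇐ 2 + 3; 2 ⇐ 1).** The acetonide is opened to diol 7, the tertiary alcohol is traced to Markovnikov hydration of the 1,1-disubstituted alkene of 6, and the C–C bond next to the stereocentre is cut to aldehyde 2 and the methallyl nucleophile 3. Cutting here places the only stereocentre in a reagent-controlled addition to a simple aryl aldehyde at the start of the route. Aldehyde 2 is the carbamate of commercial phenol 1, whose oxygen pattern (OMe ortho and OH para to the formyl group) maps onto C2, C6 and C3.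

**Ring B (18 ⇐ 17 ⇐ 16 ⇐ 15 ⇐ 14 ⇐ 13).** The silyl ether and the benzylic alcohol go back to salicylaldehyde 16, the allyl ether to catechol aldehyde 15, and that to creosol 13 through ortho-formylation (14) and demethylation. The formyl group does double duty: it becomes C6′–CH2OH and it differentiates the two catechol oxygens so that only the C2′ oxygen is allylated.

## Alternatives that were turned down

**Alternative 1:** biomimetic spirocyclisation and ring opening.
- *Disconnection:* the ether O–C1′ bond is traced to an intramolecular phenol coupling and the C1 carboxyl to the ketone carbon of benzophenone A2.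
- *Forward key step:* anodic oxidation of the ring B phenol of A2; the ring A phenol oxygen attacks C1′ and closes the five-membered benzofuranone ring of spiro cyclohexa-2,4-dienone A1. Base then cleaves the C(=O)–C1′ bond (retro-Claisen) and ring B rearomatises.
- *For:* the ether bond forms intramolecularly, so hindrance at C1′ does not matter; the carboxyl carbon arrives at the right oxidation level; both stages are known for grisan-type dienones, and the racemic spiro centre is erased.
- *Against:* A2 is a diaryl ketone with four ortho substituents and is itself hard to assemble. The oxidation must choose the ring B phenol and C1′ over other sites. 2,4-Cyclohexadienones dimerise easily. The side chain must be carried as a ketone and reduced enantioselectively late, next to the ring B functions.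
- *Comparison:* it is stronger on precedent, since every step is known and the chosen key step is untested. The chosen route offers convergence, a stereocentre set on a simple aldehyde, and fewer operations after the key step.

**Alternative 2:** Robinson-type construction of ring B.
- *Disconnection:* ring B is cut at C3′–C4′ and C1′–C6′, with the ether oxygen already on C1′ as an aryloxymethyl ketone.
- *Forward key step:* aryloxyacetoacetate A4, carrying the complete ring A, adds through C3′ to enone A5; the aryloxy-bearing C1′ then condenses on the C6′ keto group to give cyclohexenone A3. Deallylative decarboxylation with dehydrogenation aromatises ring B, and the C6′ ester is reduced.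
- *For:* the ether bond is made by plain phenol alkylation, with no hindered arylation at all; the chemistry is classical and the transient ring stereocentres vanish.
- *Against:* the fully substituted ring A salicylate (C1 ester, C6 OH) needed for A4 requires the same in-between metalation at C1 as the chosen route. The aldol must occur at the less acidic aryloxymethyl carbon. The annulation is followed by aromatisation, a selective reduction of the C6′ methyl ester beside the tert-butyl ester, and a strongly acidic ester cleavage that the electron-rich benzylic carbinol tolerates poorly.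
- *Comparison:* no step is unprecedented, which is its advantage. It is weaker in step economy and convergence, because the chiral ring A is carried through a long linear sequence, whereas the chosen route takes ring B from a cheap arene with its substituents in place.

**Alternative 3:** Danheiser benzannulation of ring A.
- *Disconnection:* ring A is built by forming C1–C2, C2–C3, C4–C5 and C5–C6 from diazo enone A7 and aryloxyalkyne A8.
- *Forward key step:* irradiation of A7 causes Wolff rearrangement to a vinylketene, which adds to the alkyne of A8 in a [2+2] sense; four-electron opening and six-electron closure give phenol A6.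
- *For:* the pericyclic cascade dictates the position of all four contiguous substituents, and the ether bond exists before the ring is made.
- *Against:* A8 is an alkynyl ether of a di-ortho-substituted phenol; it needs multi-step strong-base elimination chemistry that the allyl ether barely tolerates, and it is hydrolytically labile. A7 needs its stereocentre installed on a non-aromatic precursor. After the annulation, the flanked C2 phenol must be methylated, the benzyl-type ether removed and C1–CH2OH oxidised in two stages beside the electron-rich ring B, before the same two deprotections.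
- *Comparison:* its regiochemical guarantee is mechanistic and therefore stronger than the electronic bias relied on here. The chosen route delivers C1 directly as the acid with the methoxy group already present, from stable partners and in fewer steps.

Key step: step 13

Remark: 2-methylallylmagnesium chloride 3 is used as the commercial THF solution (it is the Grignard reagent of 3-chloro-2-methylprop-1-ene).

## Route

Step 1
Reactants: 1 4-hydroxy-2-methoxybenzaldehyde
Product: 2 4-formyl-3-methoxyphenyl N,N-diethylcarbamate
Conditions: Et2NCOCl, K2CO3, MeCN, reflux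
Reagents that add atoms: N,N-diethylcarbamoyl chloride, CCN(CC)C(Cl)=O
Why: O-carbamoylation of the potassium phenoxide; the diethylcarbamate survives the organoboron, radical and acetalisation steps and is the directing group needed in step 5.

Step 2
Reactants: 2 4-formyl-3-methoxyphenyl N,N-diethylcarbamate; 3 2-methylallylmagnesium chloride
Product: 6 4-[(1R)-1-hydroxy-3-methylbut-3-en-1-yl]-3-methoxyphenyl N,N-diethylcarbamate, via B-(2-methylallyl)diisopinocampheylborane 4 (not isolated), via diisopinocampheylborinate ester 5 (not isolated)
Conditions: (+)-Ipc2BOMe (lIpc series, from (−)-α-pinene), 3, Et2O, −78 °C → rt; then 2, −78 °C; then NaOH, H2O2, 0 °C → rt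
Reagents that add atoms: none
Why: Brown asymmetric methallylation: 3 transfers its allyl group to boron to give 4, which adds to the aldehyde through a chair Zimmerman–Traxler transition state; the lIpc reagent should attack the Re face, which for an aryl aldehyde gives the (R)-carbinol. Alkaline peroxide cleaves borinate 5; the carbamate is inert to the borane and to cold base.

Step 3
Reactants: 6 4-[(1R)-1-hydroxy-3-methylbut-3-en-1-yl]-3-methoxyphenyl N,N-diethylcarbamate
Product: 7 4-[(1R)-1,3-dihydroxy-3-methylbutyl]-3-methoxyphenyl N,N-diethylcarbamate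
Conditions: Co(acac)2 (cat.), PhSiH3, O2 (1 atm), THF, rt; aq. Na2S2O3
Reagents that add atoms: dioxygen, O=O
Why: Mukaiyama hydration: a cobalt hydride transfers a hydrogen atom to the 1,1-disubstituted alkene and the tertiary radical is trapped by O2 and reduced, so the Markovnikov tertiary alcohol should form; the benzylic stereocentre is not involved.

Step 4
Reactants: 7 4-[(1R)-1,3-dihydroxy-3-methylbutyl]-3-methoxyphenyl N,N-diethylcarbamate
Product: 8 3-methoxy-4-[(4R)-2,2,6,6-tetramethyl-1,3-dioxan-4-yl]phenyl N,N-diethylcarbamate
Conditions: 2-methoxypropene, PPTS (cat.), CH2Cl2, 0 °C → rt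
Reagents that add atoms: 2-methoxypropene, COC(C)=C
Why: Acid-catalysed acetonide formation from an enol ether ties both hydroxyls into one 1,3-dioxane, so no O–H remains for steps 5 and 13; the weak acid should not ionise the benzylic C–O bond, so the configuration is kept.

Step 5
Reactants: 8 3-methoxy-4-[(4R)-2,2,6,6-tetramethyl-1,3-dioxan-4-yl]phenyl N,N-diethylcarbamate
Product: 10 3-methoxy-4-[(4R)-2,2,6,6-tetramethyl-1,3-dioxan-4-yl]-2-(trimethylsilyl)phenyl N,N-diethylcarbamate, via C1 aryllithium 9 (not isolated)
Conditions: s-BuLi, TMEDA, THF, −78 °C; TMSCl, −78 °C → rt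
Reagents that add atoms: chlorotrimethylsilane, C[Si](C)(C)Cl
Why: Directed ortho-metalation: the carbamate is the strong director and C1–H, between the carbamate oxygen and the methoxy oxygen, is the most acidic ring position, so lithiation should give 9; it is silylated at −78 °C before an anionic ortho-Fries shift can set in.

Step 6
Reactants: 10 3-methoxy-4-[(4R)-2,2,6,6-tetramethyl-1,3-dioxan-4-yl]-2-(trimethylsilyl)phenyl N,N-diethylcarbamate
Product: 11 3-methoxy-4-[(4R)-2,2,6,6-tetramethyl-1,3-dioxan-4-yl]-2-(trimethylsilyl)phenol
Conditions: LiAlH4, THF, 0 °C → reflux; aq. potassium sodium tartrate (KNaC4H4O6)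
Reagents that add atoms: none
Why: Hydride reduction of the aryl carbamate releases the phenoxide and the amine fragment; the C–Si bond, the acetal and the methyl ether are inert to LiAlH4, and the near-neutral work-up avoids protodesilylation.

Step 7
Reactants: 11 3-methoxy-4-[(4R)-2,2,6,6-tetramethyl-1,3-dioxan-4-yl]-2-(trimethylsilyl)phenol
Product: 12 3-methoxy-4-[(4R)-2,2,6,6-tetramethyl-1,3-dioxan-4-yl]-2-(trimethylsilyl)phenyl trifluoromethanesulfonate
Conditions: PhNTf2, DBU, MeCN, rt → 40 °C
Reagents that add atoms: N-phenylbis(trifluoromethanesulfonimide), O=S(=O)(N(c1ccccc1)S(=O)(=O)C(F)(F)F)C(F)(F)F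
Why: O-triflation of the phenoxide with a mild triflyl donor under amine base gives the ortho-silylaryl triflate without exposing the acetonide to acid.

Step 8
Reactants: 13 2-methoxy-4-methylphenol (creosol)
Product: 14 2-hydroxy-3-methoxy-5-methylbenzaldehyde
Conditions: MgCl2, Et3N, (CH2O)n, MeCN, reflux; aq. HCl
Reagents that add atoms: formaldehyde (as paraformaldehyde), C=O
Why: Magnesium-mediated ortho-formylation of phenols (Casnati–Skattebøl reaction): the magnesium phenoxide directs hydroxymethylation to the only free ortho position and a second formaldehyde oxidises the benzylic alkoxide to the aldehyde.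

Step 9
Reactants: 14 2-hydroxy-3-methoxy-5-methylbenzaldehyde
Product: 15 2,3-dihydroxy-5-methylbenzaldehyde
Conditions: BBr3, CH2Cl2, −78 °C → rt; H2O
Reagents that add atoms: none
Why: Lewis-acid cleavage of the aryl methyl ether, standard for ortho-vanillin-type substrates; the aldehyde and the ring methyl are unaffected.

Step 10
Reactants: 15 2,3-dihydroxy-5-methylbenzaldehyde
Product: 16 3-(allyloxy)-2-hydroxy-5-methylbenzaldehyde
Conditions: NaH (2.2 equiv), DMSO, rt; allyl bromide (1.0 equiv)
Reagents that add atoms: allyl bromide, C=CCBr
Why: Williamson etherification of the dianion: the 2-oxide is conjugated with and chelated to the formyl group, so the 3-oxide is the more nucleophilic site and one equivalent of allyl bromide should alkylate there.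

Step 11
Reactants: 16 3-(allyloxy)-2-hydroxy-5-methylbenzaldehyde
Product: 17 2-(allyloxy)-6-(hydroxymethyl)-4-methylphenol
Conditions: NaBH4, MeOH, 0 °C
Reagents that add atoms: none
Why: Borohydride reduction of the aldehyde to the benzylic alcohol; the allyl ether and the phenol are untouched.

Step 12
Reactants: 17 2-(allyloxy)-6-(hydroxymethyl)-4-methylphenol
Product: 18 2-(allyloxy)-6-[(tert-butyldimethylsilyloxy)methyl]-4-methylphenol
Conditions: TBSCl (1.05 equiv), imidazole, CH2Cl2, 0 °C
Reagents that add atoms: tert-butyldimethylsilyl chloride, CC(C)(C)[Si](C)(C)Cl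
Why: Selective silylation: the primary alcohol reacts much faster than the hydrogen-bonded phenol with two ortho substituents, so one equivalent of silyl chloride should leave the phenol free.

Step 13
Reactants: 12 3-methoxy-4-[(4R)-2,2,6,6-tetramethyl-1,3-dioxan-4-yl]-2-(trimethylsilyl)phenyl trifluoromethanesulfonate; 18 2-(allyloxy)-6-[(tert-butyldimethylsilyloxy)methyl]-4-methylphenol; 19 carbon dioxide
Product: 23 6-[2-(allyloxy)-6-{[tert-butyl(dimethyl)silyl]oxymethyl}-4-methylphenoxy]-2-methoxy-3-[(4R)-2,2,6,6-tetramethyl-1,3-dioxan-4-yl]benzoic acid, via potassium phenoxide 20 (not isolated), via aryne 21 (not isolated), via C1 aryl anion 22 (not isolated)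
Conditions: 18 (1.5 equiv), KH, THF, 0 °C; then KF, 18-crown-6, CO2 (1 atm), slow addition of 12, 0 °C → rt; aq. citric acid (pH 4)
Reagents that add atoms: none
Why: Proposed new method: fluoride attacks the C1 silicon of 12 and triflate leaves from C6 to give aryne 21; phenoxide 20 adds to C6, and the C1 aryl anion 22, which finds no proton in the medium (THF and not acetonitrile, phenol fully deprotonated by KH so that no bifluoride forms), is carboxylated by 19. The closest known reaction types are the three-component coupling of arynes with amines and CO2 to anthranilic acids under KF/18-crown-6 in THF and the fluoride-induced O-arylation of phenols by ortho-silylaryl triflates; what is new is a phenoxide as the nucleophile in the CO2 coupling. No ring is closed and no stereocentre is created; the (4R) centre is a spectator. The step needs regioselectivity: the C2 methoxy group withdraws σ-electron density, distorts the aryne so that C6 is the more electrophilic terminus and stabilises charge at C1, so the phenoxide should enter at C6 as with 3-methoxybenzyne, and the C3 dioxanyl group is remote from both aryne carbons. It needs chemoselectivity for 20 over the product carboxylate and over fluoride, which the excess of 20 and the poor nucleophilicity of a 2,6-disubstituted benzoate should secure. It needs CO2 capture to outrun proton abstraction; the two flanking oxygen substituents stabilise 22 inductively and lower its basicity. Carbonate formation between 20 and CO2 is reversible and sterically disfavoured by the two ortho substituents, so free phenoxide should remain available.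

Step 14
Reactants: 23 6-[2-(allyloxy)-6-{[tert-butyl(dimethyl)silyl]oxymethyl}-4-methylphenoxy]-2-methoxy-3-[(4R)-2,2,6,6-tetramethyl-1,3-dioxan-4-yl]benzoic acid
Product: 24 6-[2-{[tert-butyl(dimethyl)silyl]oxymethyl}-6-hydroxy-4-methylphenoxy]-2-methoxy-3-[(4R)-2,2,6,6-tetramethyl-1,3-dioxan-4-yl]benzoic acid
Conditions: Pd(PPh3)4 (cat.), morpholine, THF, rt; aq. citric acid (pH 4)
Reagents that add atoms: none
Why: Tsuji–Trost deallylation: zerovalent palladium ionises the aryl allyl ether to a π-allyl complex that morpholine intercepts; any allyl ester formed from the carboxylate is cleaved in the same way, and the acetonide and silyl ether are inert.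

Step 15
Reactants: 24 6-[2-{[tert-butyl(dimethyl)silyl]oxymethyl}-6-hydroxy-4-methylphenoxy]-2-methoxy-3-[(4R)-2,2,6,6-tetramethyl-1,3-dioxan-4-yl]benzoic acid
Product: 25 3-[(1R)-1,3-dihydroxy-3-methylbutyl]-6-[2-hydroxy-6-(hydroxymethyl)-4-methylphenoxy]-2-methoxybenzoic acid
Conditions: AcOH/THF/H2O (3:1:1), rt
Reagents that add atoms: none
Why: Acid hydrolysis removes the strained tetramethyl-1,3-dioxane and the primary silyl ether together; the medium is only weakly acidic and the ring A carboxyl group lowers the electron density of the ring, so the benzylic C–O bond should not ionise and the R configuration should be retained.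

## Compound list

1 | 4-hydroxy-2-methoxybenzaldehyde | COc1cc(O)ccc1C=O | starting material
2 | 4-formyl-3-methoxyphenyl N,N-diethylcarbamate | CCN(CC)C(=O)Oc1ccc(C=O)c(OC)c1 | intermediate
3 | 2-methylallylmagnesium chloride | C=C(C)C[Mg]Cl | starting material
4 | B-(2-methylallyl)diisopinocampheylborane (lIpc series, from (−)-α-pinene) | C=C(C)CB([C@H]1C[C@H]2C[C@@H]([C@@H]1C)C2(C)C)[C@H]1C[C@H]2C[C@@H]([C@@H]1C)C2(C)C | intermediate (not isolated)
5 | diisopinocampheylborinate ester of 6 | CCN(CC)C(=O)Oc1ccc([C@H](OB([C@H]2C[C@H]3C[C@@H]([C@@H]2C)C3(C)C)[C@H]2C[C@H]3C[C@@H]([C@@H]2C)C3(C)C)CC(C)=C)c(OC)c1 | intermediate (not isolated)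
6 | 4-[(1R)-1-hydroxy-3-methylbut-3-en-1-yl]-3-methoxyphenyl N,N-diethylcarbamate | CCN(CC)C(=O)Oc1ccc([C@H](O)CC(C)=C)c(OC)c1 | intermediate
7 | 4-[(1R)-1,3-dihydroxy-3-methylbutyl]-3-methoxyphenyl N,N-diethylcarbamate | CCN(CC)C(=O)Oc1ccc([C@H](O)CC(C)(C)O)c(OC)c1 | intermediate
8 | 3-methoxy-4-[(4R)-2,2,6,6-tetramethyl-1,3-dioxan-4-yl]phenyl N,N-diethylcarbamate | CCN(CC)C(=O)Oc1ccc([C@H]2CC(C)(C)OC(C)(C)O2)c(OC)c1 | intermediate
9 | 2-lithio-3-methoxy-4-[(4R)-2,2,6,6-tetramethyl-1,3-dioxan-4-yl]phenyl N,N-diethylcarbamate (C1 aryllithium) | CCN(CC)C(=O)Oc1ccc([C@H]2CC(C)(C)OC(C)(C)O2)c(OC)c1[Li] | intermediate (not isolated)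
10 | 3-methoxy-4-[(4R)-2,2,6,6-tetramethyl-1,3-dioxan-4-yl]-2-(trimethylsilyl)phenyl N,N-diethylcarbamate | CCN(CC)C(=O)Oc1ccc([C@H]2CC(C)(C)OC(C)(C)O2)c(OC)c1[Si](C)(C)C | intermediate
11 | 3-methoxy-4-[(4R)-2,2,6,6-tetramethyl-1,3-dioxan-4-yl]-2-(trimethylsilyl)phenol | COc1c([C@H]2CC(C)(C)OC(C)(C)O2)ccc(O)c1[Si](C)(C)C | intermediate
12 | 3-methoxy-4-[(4R)-2,2,6,6-tetramethyl-1,3-dioxan-4-yl]-2-(trimethylsilyl)phenyl trifluoromethanesulfonate | COc1c([C@H]2CC(C)(C)OC(C)(C)O2)ccc(OS(=O)(=O)C(F)(F)F)c1[Si](C)(C)C | intermediate
13 | 2-methoxy-4-methylphenol (creosol) | COc1cc(C)ccc1O | starting material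
14 | 2-hydroxy-3-methoxy-5-methylbenzaldehyde | COc1cc(C)cc(C=O)c1O | intermediate
15 | 2,3-dihydroxy-5-methylbenzaldehyde | Oc1cc(C)cc(C=O)c1O | intermediate
16 | 3-(allyloxy)-2-hydroxy-5-methylbenzaldehyde | C=CCOc1cc(C)cc(C=O)c1O | intermediate
17 | 2-(allyloxy)-6-(hydroxymethyl)-4-methylphenol | C=CCOc1cc(C)cc(CO)c1O | intermediate
18 | 2-(allyloxy)-6-[(tert-butyldimethylsilyloxy)methyl]-4-methylphenol | C=CCOc1cc(C)cc(CO[Si](C)(C)C(C)(C)C)c1O | intermediate
19 | carbon dioxide | O=C=O | starting material
20 | potassium 2-(allyloxy)-6-[(tert-butyldimethylsilyloxy)methyl]-4-methylphenoxide | C=CCOc1cc(C)cc(CO[Si](C)(C)C(C)(C)C)c1[O-].[K+] | intermediate (not isolated)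
21 | 3-methoxy-4-[(4R)-2,2,6,6-tetramethyl-1,3-dioxan-4-yl]benzyne (C1–C6 aryne of ring A) | COC1=C([C@H]2CC(C)(C)OC(C)(C)O2)C=CC#C1 | intermediate (not isolated)
22 | potassium 6-aryloxy-2-methoxy-3-[(4R)-2,2,6,6-tetramethyl-1,3-dioxan-4-yl]phenide (C1 aryl anion) | COc1c([C@H]2CC(C)(C)OC(C)(C)O2)ccc(Oc2c(OCC=C)cc(C)cc2CO[Si](C)(C)C(C)(C)C)[c-]1.[K+] | intermediate (not isolated)
23 | 6-[2-(allyloxy)-6-{[tert-butyl(dimethyl)silyl]oxymethyl}-4-methylphenoxy]-2-methoxy-3-[(4R)-2,2,6,6-tetramethyl-1,3-dioxan-4-yl]benzoic acid | COc1c([C@H]2CC(C)(C)OC(C)(C)O2)ccc(Oc2c(OCC=C)cc(C)cc2CO[Si](C)(C)C(C)(C)C)c1C(=O)O | intermediate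
24 | 6-[2-{[tert-butyl(dimethyl)silyl]oxymethyl}-6-hydroxy-4-methylphenoxy]-2-methoxy-3-[(4R)-2,2,6,6-tetramethyl-1,3-dioxan-4-yl]benzoic acid | COc1c([C@H]2CC(C)(C)OC(C)(C)O2)ccc(Oc2c(O)cc(C)cc2CO[Si](C)(C)C(C)(C)C)c1C(=O)O | intermediate
25 | 3-[(1R)-1,3-dihydroxy-3-methylbutyl]-6-[2-hydroxy-6-(hydroxymethyl)-4-methylphenoxy]-2-methoxybenzoic acid | COc1c([C@H](O)CC(C)(C)O)ccc(Oc2c(O)cc(C)cc2CO)c1C(=O)O | target

## Step count and least certain steps

Total: 15 steps (ring A arm 7, ring B arm 5, then 3 after convergence). Longest linear sequence: 10 steps (steps 1–7 and 13–15).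

**Step 13 (key step, proposed new method).** Three things may go wrong.
- The aryl anion 22 may be protonated before it meets CO2, either by adventitious proton sources or by abstracting a benzylic or allylic hydrogen of ring B through space. This would give the ether without the carboxyl group.
- Under CO2 the phenoxide may be held as its carbonate. If the carbonate adds to the aryne through oxygen and the acyl group then shifts to C1, the carboxyl would end up as an aryl ester with the wrong connectivity.
- Fluoride may partly cleave the silyl ether.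

Fallback (known chemistry only), setting out from 12 and 18 and returning at 24: the two bonds are made in separate, established operations. Fluoride-induced O-arylation of 18 with 12 (CsF, MeCN, rt, no CO2) should give the diaryl ether tert-butyl{[3-(allyloxy)-2-{3-methoxy-4-[(4R)-2,2,6,6-tetramethyl-1,3-dioxan-4-yl]phenoxy}-5-methylbenzyl]oxy}dimethylsilane F1, with the same regiochemistry and a hydrogen at C1. Deallylation with Pd(PPh3)4 and morpholine then gives phenol 3-{[tert-butyl(dimethyl)silyl]oxymethyl}-2-{3-methoxy-4-[(4R)-2,2,6,6-tetramethyl-1,3-dioxan-4-yl]phenoxy}-5-methylphenol F2, which removes the allyl ether before any alkyllithium is used. Treatment of F2 with n-BuLi/TMEDA (two equivalents; the phenoxide forms first) should lithiate C1, the position between the two ring A oxygens, and a CO2 quench gives 24.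

**Step 5.** Lithiation may take place at the open C5 position instead of C1. The C2 methoxy group is pressed by the C3 substituent so that its methyl shields C1, which weakens the cooperative effect. Deprotonation of the benzylic acetal C–H with ring opening is a lesser risk.

Fallback, setting out from commercial 3-hydroxy-2-methoxybenzaldehyde F3 and 3, and returning at aryne 21 in step 13 (hence at 23): the regioisomeric aryne precursor is made, with oxygen on C1 and silicon on C6, by the operations of steps 1–7.
- Carbamoylation gives 3-formyl-2-methoxyphenyl N,N-diethylcarbamate F4.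
- Brown methallylation with the same lIpc reagent gives 3-[(1R)-1-hydroxy-3-methylbut-3-en-1-yl]-2-methoxyphenyl N,N-diethylcarbamate F5.
- Mukaiyama hydration gives 3-[(1R)-1,3-dihydroxy-3-methylbutyl]-2-methoxyphenyl N,N-diethylcarbamate F6.
- Acetonide formation gives 2-methoxy-3-[(4R)-2,2,6,6-tetramethyl-1,3-dioxan-4-yl]phenyl N,N-diethylcarbamate F7.
- In F7 the carbamate has only one free ortho position, C6, because the other carries the methoxy group. Lithiation and silylation can therefore only give 2-methoxy-3-[(4R)-2,2,6,6-tetramethyl-1,3-dioxan-4-yl]-6-(trimethylsilyl)phenyl N,N-diethylcarbamate F8.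
- LiAlH4 gives 2-methoxy-3-[(4R)-2,2,6,6-tetramethyl-1,3-dioxan-4-yl]-6-(trimethylsilyl)phenol F9.
- Triflation gives 2-methoxy-3-[(4R)-2,2,6,6-tetramethyl-1,3-dioxan-4-yl]-6-(trimethylsilyl)phenyl trifluoromethanesulfonate F10.
- With fluoride, F10 loses silicon from C6 and triflate from C1 and gives the same aryne 21.

**Step 2.** Facial selectivity may be incomplete, because the ortho methoxy group and the magnesium salts can loosen the transition state. No later step would raise the enantiomeric purity.

Fallback, setting out from 7 and returning at 7: the centre is reset by catalytic ketone reduction. MnO2 in CH2Cl2 should oxidise the benzylic alcohol of 7 selectively to the β-hydroxy ketone 4-(3-hydroxy-3-methylbutanoyl)-3-methoxyphenyl N,N-diethylcarbamate F11. Noyori asymmetric transfer hydrogenation with RuCl[(R,R)-TsDPEN](p-cymene) in HCO2H/Et3N should then return 7 as the (R)-carbinol, by analogy with the reduction of aryl methyl ketones to (R)-1-arylethanols by this catalyst enantiomer.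

**Step 15.** The benzylic C–O bond may ionise while the slower silyl ether hydrolysis is still under way. This would erode the configuration or lead to elimination at the tertiary alcohol.

Fallback, setting out from 24 and returning at 25: the two deprotections are separated so that the acetal sees only the mildest acid. Buffered fluoride (TBAF, AcOH, THF) removes the silyl ether to give 6-[2-hydroxy-6-(hydroxymethyl)-4-methylphenoxy]-2-methoxy-3-[(4R)-2,2,6,6-tetramethyl-1,3-dioxan-4-yl]benzoic acid F12. The acetonide is then exchanged into the solvent by methanolysis with PPTS in MeOH at rt, which gives 25.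

## Further compounds

F1 | step 13 | tert-butyl{[3-(allyloxy)-2-{3-methoxy-4-[(4R)-2,2,6,6-tetramethyl-1,3-dioxan-4-yl]phenoxy}-5-methylbenzyl]oxy}dimethylsilane | COc1c([C@H]2CC(C)(C)OC(C)(C)O2)ccc(Oc2c(OCC=C)cc(C)cc2CO[Si](C)(C)C(C)(C)C)c1
F2 | step 13 | 3-{[tert-butyl(dimethyl)silyl]oxymethyl}-2-{3-methoxy-4-[(4R)-2,2,6,6-tetramethyl-1,3-dioxan-4-yl]phenoxy}-5-methylphenol | COc1c([C@H]2CC(C)(C)OC(C)(C)O2)ccc(Oc2c(O)cc(C)cc2CO[Si](C)(C)C(C)(C)C)c1
F3 | step 5 | 3-hydroxy-2-methoxybenzaldehyde | COc1c(O)cccc1C=O
F4 | step 5 | 3-formyl-2-methoxyphenyl N,N-diethylcarbamate | CCN(CC)C(=O)Oc1cccc(C=O)c1OC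
F5 | step 5 | 3-[(1R)-1-hydroxy-3-methylbut-3-en-1-yl]-2-methoxyphenyl N,N-diethylcarbamate | CCN(CC)C(=O)Oc1cccc([C@H](O)CC(C)=C)c1OC
F6 | step 5 | 3-[(1R)-1,3-dihydroxy-3-methylbutyl]-2-methoxyphenyl N,N-diethylcarbamate | CCN(CC)C(=O)Oc1cccc([C@H](O)CC(C)(C)O)c1OC
F7 | step 5 | 2-methoxy-3-[(4R)-2,2,6,6-tetramethyl-1,3-dioxan-4-yl]phenyl N,N-diethylcarbamate | CCN(CC)C(=O)Oc1cccc([C@H]2CC(C)(C)OC(C)(C)O2)c1OC
F8 | step 5 | 2-methoxy-3-[(4R)-2,2,6,6-tetramethyl-1,3-dioxan-4-yl]-6-(trimethylsilyl)phenyl N,N-diethylcarbamate | CCN(CC)C(=O)Oc1c([Si](C)(C)C)ccc([C@H]2CC(C)(C)OC(C)(C)O2)c1OC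
F9 | step 5 | 2-methoxy-3-[(4R)-2,2,6,6-tetramethyl-1,3-dioxan-4-yl]-6-(trimethylsilyl)phenol | COc1c(O)c([Si](C)(C)C)ccc1[C@H]1CC(C)(C)OC(C)(C)O1
F10 | step 5 | 2-methoxy-3-[(4R)-2,2,6,6-tetramethyl-1,3-dioxan-4-yl]-6-(trimethylsilyl)phenyl trifluoromethanesulfonate | COc1c(OS(=O)(=O)C(F)(F)F)c([Si](C)(C)C)ccc1[C@H]1CC(C)(C)OC(C)(C)O1
F11 | step 2 | 4-(3-hydroxy-3-methylbutanoyl)-3-methoxyphenyl N,N-diethylcarbamate | CCN(CC)C(=O)Oc1ccc(C(=O)CC(C)(C)O)c(OC)c1
F12 | step 15 | 6-[2-hydroxy-6-(hydroxymethyl)-4-methylphenoxy]-2-methoxy-3-[(4R)-2,2,6,6-tetramethyl-1,3-dioxan-4-yl]benzoic acid | COc1c([C@H]2CC(C)(C)OC(C)(C)O2)ccc(Oc2c(O)cc(C)cc2CO)c1C(=O)O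
A1 | alternative 1 | spiro grisadienedione (benzofuran-3-one spiro-fused at C1′ to a cyclohexa-2,4-dienone; racemic at the spiro carbon) | COc1c(C(=O)CC(C)(C)O[Si](CC)(CC)CC)ccc2OC3(C(=O)c12)C(=O)C=C(C)C=C3CO[Si](c1ccccc1)(c1ccccc1)C(C)(C)C
A2 | alternative 1 | 2,2′-dihydroxybenzophenone precursor (ring A C1–C(=O)–C1′ ring B) | COc1c(C(=O)CC(C)(C)O[Si](CC)(CC)CC)ccc(O)c1C(=O)c1c(O)cc(C)cc1CO[Si](c1ccccc1)(c1ccccc1)C(C)(C)C
A3 | alternative 2 | 2-aryloxycyclohex-2-enone with the ring B substituents (mixture at C3′ and C4′) | COc1c([C@H]2CC(C)(C)OC(C)(C)O2)ccc(OC2=C(C(=O)OC)CC(C)C(C(=O)OCC=C)C2=O)c1C(=O)OC(C)(C)C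
A4 | alternative 2 | allyl 4-aryloxyacetoacetate carrying ring A as its tert-butyl ester | COc1c([C@H]2CC(C)(C)OC(C)(C)O2)ccc(OCC(=O)CC(=O)OCC=C)c1C(=O)OC(C)(C)C
A5 | alternative 2 | methyl (E)-2-oxopent-3-enoate | C/C=C/C(=O)C(=O)OC
A6 | alternative 3 | ring A phenol (C2–OH) with C1–CH2O-p-methoxybenzyl, C6–O–ring B and the (4R)-dioxanyl group on C3 | Oc1c([C@H]2CC(C)(C)OC(C)(C)O2)ccc(Oc2c(OCC=C)cc(C)cc2CO[Si](C)(C)C(C)(C)C)c1COCc1ccc(OC)cc1
A7 | alternative 3 | (E)-1-diazo-4-[(4R)-2,2,6,6-tetramethyl-1,3-dioxan-4-yl]but-3-en-2-one | [N-]=[N+]=CC(=O)/C=C/[C@H]1CC(C)(C)OC(C)(C)O1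
A8 | alternative 3 | ring B aryl 3-(p-methoxybenzyloxy)prop-1-ynyl ether | COc1ccc(COCC#COc2c(OCC=C)cc(C)cc2CO[Si](C)(C)C(C)(C)C)cc1
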